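Assumption (remark on the chemistry): the enzymes and their cofactors are treated as purchasable or recombinantly expressed catalysts, so only arachidonic acid and dioxygen count as starting materials, and the route is laid out for the small scale that a self-inactivating synthase allows.

## Analysis of the target

Compound 7 is a prostanoid built on a cyclopentanone (ring atoms C8–C12) that carries the acid chain C1–C7 on C8, a 3-oxooctyl chain C13–C20 on C12, a secondary alcohol on C9 and the ring ketone at C11. Its three stereocentres all lie on the ring, C8 (R), C9 (S) and C12 (R), with the two chains trans to each other and the C9 hydroxyl cis to the C8 chain. The only alkene is the Z-C5=C6 double bond, so an unselective hydrogenation is excluded, and the two ketones (C11 and C15) must stay distinct from each other and from the free acid. The most fragile element is the β-hydroxy ketone C9(OH)–C10–C11(=O), which loses the hydroxyl by β-elimination under base or on long standing in water, and C12 is enolisable towards C11, although the trans arrangement is the stable one. The difficulty therefore lies in the ring oxygen pattern: a route that builds the ring first must tell two ring oxygens apart with protecting groups and unveil a base-labile aldol at the very end. The strategy rests on the chain numbering: 7 is a C20 acid in which the C8–C12 bond is closed, oxygen sits on C9, C11 and C15, and C5=C6 is a Z alkene left over from a skipped polyene, which is the imprint that a fatty-acid cyclooxygenase leaves on the all-Z tetraenoic acid 1. Both ring oxygens can come from one bridging molecule of dioxygen 2 that spans C9 and C11 on the same face, and what then remains (saturated C13–C14, ketone at C15) is a redox isomerisation confined to the lower chain.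

## Retrosynthetic reasoning

**From 7 to 6.** The two C–H bonds at C13 and C14 are removed, giving the E-enone 6. A saturated ethylene unit next to a ketone is the retron of a conjugate reduction, and the enone is one oxidation step from the allylic alcohol that the cascade delivers. The forward reaction must reduce only the conjugated alkene, while the isolated Z-C5=C6 alkene, the C11 ketone and the aldol unit survive. A hydride-transferring 13-reductase meets this at neutral pH.

**From 6 to 5.** The C15 carbonyl is traced back to the 15S allylic alcohol of 5. The oxidation is placed before the alkene reduction because the reductase needs the carbonyl to activate C13=C14. The forward reaction must oxidise the C15 alcohol and leave the C9 alcohol alone. A 15-hydroxy dehydrogenase reads the allylic 15S carbinol and does this without protecting groups.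

**From 5 to 4.** The β-hydroxy ketone of 5 is the retron of a Kornblum–DeLaMare-type opening of a 9,11-endoperoxide. Reconnecting O9 to O11 and returning a hydrogen to C11 gives 4. This places both ring oxygens cis from a single peroxide bridge and removes any need to differentiate them. The forward reaction must take the hydrogen from C11 and not from C9, and a D-type synthase enforces this sense of opening.

**From 4 through 3 to 1 and 2.** This is the key disconnection. One C–C bond (C8–C12) and three C–O bonds (C9–O, C11–O, C15–O) are cut, which opens the cyclopentane and the dioxolane and returns the E-C13=C14 alkene to the skipped Z,Z-diene. What remains is the commercial tetraene 1 and two molecules of 2. Hydroperoxide 3 is the immediate cascade product and is reduced to 4 in the same enzyme. The cut is made here because every bond formed lies on the C8–C15 segment, where the skipped alkenes of 1 are pre-positioned for two 5-exo radical closures, while C1–C7 and C16–C20 ride along unchanged. The forward reaction must control the site of hydrogen abstraction, the faces of both oxygen additions and the trans disposition of the chains. The protein supplies all of this, whereas the free radical chain would not.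

## Alternatives that were turned down

**Alternative 1: iodoacetal radical cyclisation with enone trapping.**
- Disconnection: C7–C8 and C12–C13 are cut across a cyclopentene. The precursor is iodoacetal A2, a cyclopentene that already carries the C9 and C11 oxygens cis and in enantiopure form.
- Key step: Bu3SnH and AIBN give a C7 radical that closes 5-exo onto C8 (cis-fused tetrahydrofuran acetal). The resulting C12 radical is intercepted on the convex face by oct-1-en-3-one A3, giving A1.
- For: C8 and C12 are set relative to the existing C9 and C11 oxygens in one operation. With A3 the lower chain arrives already saturated and with its C15 ketone, exactly as 7 needs it. On this point the alternative is stronger than the chosen route, which spends two redox steps on the chain. It is also scalable and handles no peroxide.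
- Against: the bimolecular trapping competes with hydrogen transfer from the stannane to the C12 radical, and A3 tends to oligomerise under radical conditions. More seriously, the ring oxygens of A1 come out the wrong way round for this target: C11 carries the silyl ether and must become the ketone, while C9 must end as the free alcohol. The C15 ketone must be masked before a basic Wittig extension of the lactol, C9 protected, C11 unmasked and oxidised, and the aldol unveiled last. With the preparation of A2 this comes to about a dozen steps.
- Comparison: the chosen route is four steps without protecting groups, because the endoperoxide opening delivers the 9-hydroxy-11-ketone directly.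

**Alternative 2: amine-catalysed aldol dimerisation of succinaldehyde.**
- Disconnection: C8–C9 and C11–C12 are cut by aldol logic into two molecules of succinaldehyde A5.
- Key step: (S)-proline and then dibenzylammonium trifluoroacetate effect an intermolecular aldol, an intramolecular aldol condensation and lactol closure, giving bicyclic enal lactol A4.
- For: the enantioenriched ring with C8 and C9 set is reached in one step from a very cheap feedstock. The formyl carbon of A4 is excised later and leaves a carbonyl at C11, which fits the oxidation pattern of 7 well. On cost and scalability it is clearly stronger than an enzymatic cascade.
- Against: the dimerisation of A5 competes with oligomerisation, so throughput at the first step should be low. The lower chain must enter by conjugate addition as an sp3 3-oxooctyl nucleophile with its ketone masked. The C11 ketone would then face the basic ylide of the lactol olefination with an oxygen leaving group at C9 in the β-position. Reduction, protection and late re-oxidation would be needed, roughly doubling the step count.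
- Comparison: the chosen route sets all three ring stereocentres and both ring oxygens at once and never exposes the aldol to base.

**Alternative 3: desymmetrising Pauson–Khand reaction.**
- Disconnection: C8–C9, C10–C11 and C11–C12 are cut, leading to divinyl acetal enyne A7.
- Key step: [Rh(CO)2Cl]2 (monovalent rhodium) with (S)-BINAP and AgOTf under CO joins the alkyne of A7, one of its two enantiotopic vinyl ethers and CO to give bicyclic enone A6.
- For: it is convergent. The ring, the C11 carbonyl and the ketal-protected lower chain are assembled in one step from an achiral acyclic precursor. In skeletal bond count per step it matches the chosen key step.
- Against: vinyl ethers are reluctant Pauson–Khand partners, and differentiating two of them on a small acetal carbon is a demanding enantiotopic-group selection. Only C9 is set in A6. C8 and C12 remain as a tetrasubstituted enone whose reduction must deliver the cis ring fusion and then rely on equilibration at C12. Any hydrogenation would also touch the residual vinyl ether. The β-alkoxy ketone (C9–O, C11=O) is again prone to elimination during the later Wittig step.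
- Comparison: one stereocentre from a catalyst whose selectivity is uncertain, against five fixed by an enzyme acting on its native substrate.

Key step: step 1

## Route

**Step 1**
Reactants: 1 arachidonic acid ((5Z,8Z,11Z,14Z)-icosa-5,8,11,14-tetraenoic acid); 2 dioxygen (two molecules per molecule of 1)
Product: 4 prostaglandin H2 (9α,11α-epidioxy-15S-hydroxyprosta-5Z,13E-dienoic acid), via prostaglandin G2 3 (not isolated)
Conditions: ovine prostaglandin-endoperoxide synthase 1 (or recombinant human isoform 2), hemin (C34H32ClFeN4O4, cat.), hydroquinone, O2-saturated Tris·HCl pH 8.0, 25 °C, about 2 min, sub-millimolar 1; then citric acid to pH 3–4, Et2O, 0 °C; SiO2, Et2O/hexane, −20 °C; kept in acetone at −78 °C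
Reagents that add atoms: none
Why: The peroxidase cycle of the enzyme generates the Tyr-385 radical, which abstracts the pro-S hydrogen at C13 of bound 1; the C11–C15 pentadienyl radical takes up the first molecule of 2 at C11 on the face opposite the departing hydrogen (11R). The C11 peroxyl radical adds to C9 of the C8=C9 alkene by 5-exo-trig closure (1,2-dioxolane ring, C9–O bond), and the C8 radical adds to C12 of the C12=C13 alkene by a second 5-exo-trig closure (cyclopentane ring, C8–C12 bond), so the two rings together make the 2,3-dioxabicyclo[2.2.1]heptane. The C13–C15 allyl radical traps the second molecule of 2 at C15 (15S, new E-C13=C14 alkene), hydrogen return from the tyrosine gives hydroperoxide 3, and the peroxidase site reduces its O–O bond to the alcohol of 4 with hydroquinone as two-electron donor. The closest known reaction type is the enzyme's native bis-dioxygenation of 1, mechanistically a peroxyl-radical 5-exo/5-exo cascade of the kind seen in polyene autoxidation. All five new stereocentres (C8, C9, C11, C12, C15) are fixed by the protein: the bound chain conformation decides the faces of both oxygen additions and forces the C8 and C12 substituents trans, whereas the unconstrained radical prefers the cis-dialkyl ring. The step needs abstraction at C13 rather than at the other doubly allylic positions C7 and C10, first oxygenation at C11, and an untouched Z-C5=C6 alkene. The substrate secures this through its all-Z skipped tetraene, which places C13 beneath the tyrosyl radical when the carboxylate is anchored at the channel mouth, and through the position of C5=C6 outside the reacting C8–C15 segment.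

**Step 2**
Reactants: 4 prostaglandin H2
Product: 5 prostaglandin D2 (9α,15S-dihydroxy-11-oxoprosta-5Z,13E-dienoic acid)
Conditions: haematopoietic prostaglandin D synthase (recombinant human), glutathione (cat.), MgCl2, Tris·HCl pH 8.0, 25 °C, 1–2 min, 4 added in cold acetone; then citric acid to pH 4, EtOAc, 0 °C; SiO2, EtOAc/hexane/AcOH
Reagents that add atoms: none
Why: Enzymatic Kornblum–DeLaMare-type isomerisation: the active-site glutathione thiolate attacks O11, the O–O bond breaks with protonation of O9, and loss of the C11 hydrogen from the S–O intermediate gives the C11 ketone and returns the thiol. The protein directs the opening to the 9-hydroxy-11-ketone, C8, C9, C12 and C15 are not touched, and a high enzyme loading is meant to keep the reaction ahead of the uncatalysed decay of the endoperoxide.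

**Step 3**
Reactants: 5 prostaglandin D2
Product: 6 15-keto-prostaglandin D2 (9α-hydroxy-11,15-dioxoprosta-5Z,13E-dienoic acid)
Conditions: 15-hydroxyprostaglandin dehydrogenase (NAD+-dependent, recombinant human), NAD+ (cat.), water-forming NADH oxidase, air, Tris·HCl pH 7.5, no thiol additive, 25 °C; then citric acid to pH 4, EtOAc, 0 °C; crude 6 used at once
Reagents that add atoms: none
Why: Enzymatic alcohol dehydrogenation: hydride passes from C15 to NAD+, which the oxidase regenerates with air, so the oxidation is pulled to completion. The enzyme recognises the allylic 15S carbinol and should leave the C9 alcohol alone; neutral pH, short contact and the absence of thiols protect the aldol unit and the new Michael acceptor.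

**Step 4**
Reactants: 6 15-keto-prostaglandin D2
Product: 7 13,14-dihydro-15-keto-prostaglandin D2 ((5Z)-7-[(1R,2R,5S)-5-hydroxy-3-oxo-2-(3-oxooctyl)cyclopentyl]hept-5-enoic acid)
Conditions: 15-oxoprostaglandin 13-reductase (prostaglandin reductase 1, recombinant human), NADP+ (cat.), D-glucose (excess), glucose dehydrogenase, KH2PO4/K2HPO4 buffer pH 7.0, 25 °C; then citric acid to pH 4, EtOAc; reversed-phase HPLC, MeCN/H2O/AcOH; stored cold
Reagents that add atoms: none
Why: Enzymatic conjugate reduction of an enone: NADPH delivers hydride to C13 and the enolate is protonated at C14, with glucose dehydrogenase recycling the cofactor and hydrolysis of the gluconolactone making the recycling irreversible. The isolated Z-C5=C6 alkene and the C11 ketone are not substrates, no stereocentre is created, and C12 stays in the trans arrangement, which is also the thermodynamically preferred one.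

## Compound list

1 | arachidonic acid ((5Z,8Z,11Z,14Z)-icosa-5,8,11,14-tetraenoic acid) | CCCCC/C=C\C/C=C\C/C=C\C/C=C\CCCC(=O)O | starting material
2 | dioxygen | O=O | starting material
3 | prostaglandin G2 (9α,11α-endoperoxide with 15S hydroperoxide) | CCCCC[C@H](OO)/C=C/[C@H]1[C@H]2C[C@H](OO2)[C@@H]1C/C=C\CCCC(=O)O | intermediate
4 | prostaglandin H2 (9α,11α-endoperoxide with 15S alcohol) | CCCCC[C@H](O)/C=C/[C@H]1[C@H]2C[C@H](OO2)[C@@H]1C/C=C\CCCC(=O)O | intermediate
5 | prostaglandin D2 (9α-hydroxy-11-ketone with 15S alcohol) | CCCCC[C@H](O)/C=C/[C@H]1C(=O)C[C@H](O)[C@@H]1C/C=C\CCCC(=O)O | intermediate
6 | 15-keto-prostaglandin D2 (9α-hydroxy-11-ketone with E-13-en-15-one) | CCCCCC(=O)/C=C/[C@H]1C(=O)C[C@H](O)[C@@H]1C/C=C\CCCC(=O)O | intermediate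
7 | 13,14-dihydro-15-keto-prostaglandin D2 | CCCCCC(=O)CC[C@H]1C(=O)C[C@H](O)[C@@H]1C/C=C\CCCC(=O)O | target

## Step count and risk

Total step count: 4. Longest linear sequence: 4 steps (1 → 4 → 5 → 6 → 7). Step 2 is the native reaction of its enzyme on its native substrate and is judged the most secure. The least certain steps are the following.

**Step 1 (key step).** The most likely failure is loss of 4 between its formation and its use. The strained endoperoxide is expected to rearrange and fragment in the aqueous phase and on silica during isolation. Mechanism-based self-inactivation of the synthase also caps the conversion of 1, and an under-supplied peroxidase cycle would leave the hydroperoxide stage unreduced. The fallback gives up the isolation and couples the cascade to the next enzyme. Acid 1 is incubated under 2 with the synthase, hemin, phenol as co-reductant (so that no thiol-reactive quinone forms), the haematopoietic D synthase and glutathione in one buffer. Endoperoxide 4 is then isomerised as fast as it leaves the cyclooxygenase site. The fallback sets out from 1 and 2 and comes back to the route at 5, passing 3 and 4 only as transients. It makes no compound outside the list, so its entry is F0.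

**Step 3.** The most likely failure is slow turnover, since the dehydrogenase is tuned to other ring types and may accept the 11-keto ring sluggishly. A long incubation would allow dehydration of the aldol unit of 5 and 6. It would also allow enolisation at C12 of 6, which is α to C11=O and γ to the new enone, leading to epimerisation or migration of the alkene towards C12. The fallback is a chemical allylic oxidation. Alcohol 5 is treated with DDQ in dioxane at room temperature (or with activated MnO2 in CH2Cl2). This dehydrogenates the allylic C15 carbinol and leaves the non-allylic C9 alcohol, in a non-aqueous, weakly acidic medium that spares the aldol. The fallback sets out from 5 and comes back at 6. It makes no compound outside the list, so its entry is F0.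

**Step 4.** The most likely failure is consumption of 6 before it is reduced, by Michael addition of nucleophiles in the medium or by isomerisation through the dienolate spanning C11 to C15. A poor fit of the 11-keto ring in a reductase whose usual substrates carry an 11-hydroxyl is also possible. The fallback is a chemical 1,4-reduction. Enone 6 is treated with Pd(PPh3)4 (zerovalent palladium, catalytic) and AcOH in THF at room temperature, with Bu3SnH added slowly and in excess, since the free acid consumes part of it. Hydrostannation gives a tin enolate that acetic acid protonates. The isolated Z alkene and the saturated C11 ketone do not react, and the medium stays slightly acidic. The hexameric copper hydride [(Ph3P)CuH]6 would effect the same reduction but is not preferred: the free acid of 6 destroys hydride by protonolysis, and basic copper alkoxides endanger the aldol, so the acid and alcohol would first have to be silylated. The fallback sets out from 6 and comes back at 7. It makes no compound outside the list, so its entry is F0.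

## Further compounds

F0 | step 1 | none | none
F0 | step 3 | none | none
F0 | step 4 | none | none
A1 | alternative 1 | bicyclic ethyl acetal with 3-oxooctyl on C12 and tert-butyldimethylsilyl ether on C11 (product of the radical cyclisation and trapping) | CCCCCC(=O)CC[C@H]1[C@H](O[Si](C)(C)C(C)(C)C)C[C@@H]2OC(OCC)C[C@H]12
A2 | alternative 1 | iodoacetal of cis-4-(tert-butyldimethylsilyloxy)cyclopent-2-en-1-ol (radical precursor, acetal carbon as a mixture) | CCOC(CI)O[C@@H]1C=C[C@H](O[Si](C)(C)C(C)(C)C)C1
A3 | alternative 1 | oct-1-en-3-one | CCCCCC(=O)C=C
A4 | alternative 2 | bicyclic enal lactol (formyl on C11, alkene C11=C12, lactol carbon C6 as a mixture) | O=CC1=C[C@H]2CC(O)O[C@H]2C1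
A5 | alternative 2 | succinaldehyde | O=CCCC=O
A6 | alternative 3 | bicyclic enone (C11 ketone, alkene C8=C12, vinyl acetal at C6 as a mixture, C15 as dioxolane) | CCCCCC1(OCCO1)CCC2=C3CC(OC=C)O[C@H]3CC2=O
A7 | alternative 3 | divinyl acetal enyne (C15 as dioxolane) | CCCCCC1(OCCO1)CCC#CCC(OC=C)OC=C
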